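Side product and target both come from one intermediate, so follow one molecule of substrate: after it meets coupling partner, it stands at a fork.

| flask | substrate | coupling partner | remark | time |
|---|---|---|---|---|
| Sunday's | 0.26 M | 0.312 M | run made earlier |  |
| Monday's | 0.36 M | 0.312 M | run made earlier |  |
| Saturday's | 0.57 M | 0.312 M | run made earlier |  |
| amber | 0.26 M | 0.312 M | everything together at the start | 1.5 h |
| blue | 0.26 M (in portions, 2, over 80 min) | 0.312 M | first portion at the start, last at 80 min | 1.5 h |
| teal | 0.26 M | 0.312 M (fed, over 80 min) | all else is in the flask from the start; the feed brings no volume worth counting | 1.5 h |
| green | 0.26 M (fed, over 80 min) | 0.312 M | all else is in the flask from the start; the feed brings no volume worth counting | 1.5 h |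

- Sunday's (time / min: side product / %, target / %): 6.00: 26.3, 2.7; 20.0: 52.4, 5.3; 40.0: 64.3, 6.1; 50.0: 67.5, 6.3
- Monday's (time / min: side product / %, target / %): 8.00: 31.2, 2.4; 15.0: 42.4, 4.6; 40.0: 56.7, 5.4; 90.0: 62.6, 5.8
- Saturday's (time / min: side product / %, target / %): 25.0: 40.4, 4.0; 50.0: 44.1, 4.4; 60.0: 43.6, 4.5; 90.0: 44.3, 4.5

(scatter of a reading: 0.3 percentage points)

- steps thought possible: substrate + coupling partner -> intermediate; intermediate -> target; 2 coupling partner -> homo dimer; intermediate -> side product

- which flask leads in amount of side product, in percent of the substrate charged ("all alike" within 1.5 percentage points) (amber / blue / teal / green / all alike)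
- how much side product is there at the end, in percent of the substrate charged: amber
- how much side product is there at the end, in percent of the substrate charged: blue
- how much side product is there at the end, in percent of the substrate charged: teal
- how much side product is there at the end, in percent of the substrate charged: green

1. Take Sunday's last reading. Side product over side product plus target gives 91.5%. This is the fork share, the chance that a molecule passing the fork becomes side product; the usual term is selectivity.
2. Monday's and Saturday's runs have more substrate, yet their last readings give 91.5% and 90.8%. So your rule is: side product ≈ fork share × substrate consumed.
3. Amber has Sunday's charges, and it is read at 1.5 h instead of 50.0 min.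
4. At 50.0 min in Sunday's run, c(substrate) is down to 0.0681 M and c(coupling partner) is at most 0.120 M. Their product is at least ten times smaller than at the start, so the first step has slowed.
5. Sunday's run gained 3.2 percentage points in its last 10.0 min. Kept up, that pace would give 80.3%. Because the pace is falling, I place amber between 67.5% and that figure.
6. The forecast names amber as leader, with amber 73.5% (71.5% to 75.5%), blue 46.7% (43.5% to 50%), teal 66.5% (62% to 71%) and green 45.2% (41% to 50%). One of its grounds: “The intermediate seems short-lived”.
7. The flasks give amber as leader, with amber 73.2%, blue 46.3%, teal 69.4% and green 42.3%. Each lies inside the forecast's range.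

    substrate + coupling partner → intermediate (k = 0.269 /M/min)
    intermediate → target (k = 0.114 /min)
    2 coupling partner → homo dimer (k = 0.0587 /M/min)
    intermediate → side product (k = 1.20 /min)

8. In amber, 19.8% of the substrate is left at 1.50 h, and the fork share turns the rest into 73.4%, beside the 73.2% found. The share has no term for intermediate still in the flask, but amber holds 0.0733% of it then. In green at 0.669 h, the half-life of intermediate by the side-product step is 0.58 min, far shorter than the 0.61 h of coupling partner by the first step.
9. Now read green on to 4.0 h, where 47.8% of the substrate is left. The fork share gives 47.8%, and the computed side product is 47.7%.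

Readings and results were generated by integration from invented constants; scatter was added.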